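**Assumption:** enantiopure (S)-β-butyrolactone and ethyl L-lactate are treated as catalogue chiral-pool materials. Compounds 3, 6 and 10 are treated as catalogue achiral materials.

## Retrosynthetic overview
1. Target ⇒ its 4,4''-di-O-benzyl ether (one final hydrogenolysis).
2. Fragment union at C7'–C1' (sp3–sp2): Ni/photoredox deoxygenative arylation of a primary alcohol (ring A plus C7–C8–C8'–C7') with an aryl bromide (rings B and C).
3. Left half, C7–C8: light-driven Ni-catalysed decarboxylative benzylation that opens trans-3,4-dimethyl-β-lactone with inversion. The lactone comes from (S)-β-butyrolactone by trans-selective enolate methylation, so C8 is bought and C8' is controlled by it.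
4. Right half: C8''–O by Mitsunobu inversion of ethyl L-lactate (C8'' bought). C7''–C1'' by Felkin–Anh aryl-titanium addition to the derived aldehyde (C7'' controlled by C8'').
5. No ring is built. All three arenes are bought intact, and the only ring event is opening of the β-lactone.

## Route

**Step 1**
Reactants: 1, (S)-β-butyrolactone [(4S)-4-methyloxetan-2-one]
Product: 2, (3S,4S)-3,4-dimethyloxetan-2-one (trans). Mapping: C4 = future C8, C3 = future C8', C2 = future C7'.
Conditions: LDA (1.05 equiv), THF, −95 °C, 10 min; MeI (4 equiv), −95 → −78 °C, 2 h; AcOH quench; short-path distillation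
Reagents that add atoms: iodomethane, CI
Why: β-Lactone enolate alkylation, in which the flat four-membered lithium enolate (β-elimination geometrically blocked) is methylated anti to the C4 methyl, so the bought centre sets C3 as the trans isomer (expected ≥10:1).

**Step 2**
Reactants: 2, (3S,4S)-3,4-dimethyloxetan-2-one; 3, 2-[4-(benzyloxy)-3-methoxyphenyl]acetic acid (1.5 equiv)
Product: 4, (2S,3S)-4-[4-(benzyloxy)-3-methoxyphenyl]-2,3-dimethylbutanoic acid
Conditions: Ni(cod)2 (10 mol %), dtbbpy (12 mol %), Ir[dF(Me)ppy]2(dtbbpy)PF6 (2 mol %), K2CO3 (1.6 equiv), MeCN (anhydrous, halide-free), 450 nm LEDs, 20 °C, 24 h; 1 M HCl work-up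
Reagents that add atoms: none beyond the numbered reactants (CO2 is lost from 3)
Why: Proposed new method: excited Ir oxidises the electron-rich arylacetate, which loses CO2 to give the benzyl radical, while soft (dtbbpy)Ni(0) attacks the strained alkyl C4–O bond from the rear (SN2-type oxidative addition, inversion) to give a five-membered nickelalactone whose ring geometry blocks β-hydride elimination; radical capture gives Ni(III), C(sp3)–C(sp3) reductive elimination proceeds with retention, and Ir(II) returns Ni(I) to Ni(0), so the cycle is redox-neutral, forms C7–C8 with net inversion (8S) and leaves C3 (C8') untouched, and halide is excluded to avoid a stereoablative β-halo-acid radical path; the closest known reaction types are metallaphotoredox decarboxylative sp3–sp3 coupling of acids with alkyl halides, stereoinvertive Ni-catalysed ring-opening cross-coupling of aziridines, and organocuprate SN2 opening of β-lactones.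

**Step 3**
Reactants: 4, the (2S,3S)-acid
Product: 5, (2S,3S)-4-[4-(benzyloxy)-3-methoxyphenyl]-2,3-dimethylbutan-1-ol
Conditions: BH3·SMe2 (2 equiv), THF, 0 °C → rt; MeOH quench
Reagents that add atoms: none
Why: Chemoselective borane reduction of a carboxylic acid via the acyloxyborane, with no enolisable intermediate, so both centres and the benzyl and methyl ethers are untouched.

**Step 4**
Reactants: 6, 4-bromo-2,6-dimethoxyphenol; 7, ethyl (S)-lactate
Product: 8, ethyl (2R)-2-(4-bromo-2,6-dimethoxyphenoxy)propanoate
Conditions: PPh3, DIAD (1.3 equiv each), THF, 0 °C → rt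
Reagents that add atoms: none beyond the numbered reactants
Why: Mitsunobu etherification, in which clean SN2 displacement of the lactate alkoxyphosphonium by the phenoxide inverts the bought (S) centre to the required 8''R aryl ether.

**Step 5**
Reactants: 8, the (R)-ester
Product: 9, (2R)-2-(4-bromo-2,6-dimethoxyphenoxy)propanal (used crude, at once)
Conditions: DIBAL-H (1.05 equiv), CH2Cl2, −78 °C, 1 h; MeOH then Rochelle salt
Reagents that add atoms: none
Why: Partial DIBAL-H reduction of an α-alkoxy ester, in which the chelated aluminium hemiacetal persists at −78 °C so reduction stops at the aldehyde, and the non-basic work-up preserves C8'' and the aryl bromide.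

**Step 6**
Reactants: 9, the (R)-aldehyde; 10, 1-(benzyloxy)-4-bromo-2-methoxybenzene (1.5 equiv)
Product: 11, (1S,2R)-1-[4-(benzyloxy)-3-methoxyphenyl]-2-(4-bromo-2,6-dimethoxyphenoxy)propan-1-ol (erythro)
Conditions: 10, n-BuLi, THF, −78 °C; ClTi(OiPr)3 (1.6 equiv), −78 → −40 °C; then 9, −78 → −20 °C
Reagents that add atoms: none beyond the numbered reactants
Why: Non-chelation (polar Felkin–Anh/Cornforth) addition of a weakly Lewis-acidic aryltitanium triisopropoxide, in which attack anti to the C–OAr bond makes C8'' set C7'' as S (erythro, expected ≥8:1; the threo isomer is removed by chromatography) and ArTi does not exchange with the substrate's bromide.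

**Step 7**
Reactants: 5, the (2S,3S)-alcohol (1.5 equiv); 11, the erythro aryl bromide (1.0 equiv)
Product: 12, (1S,2R)-1-[4-(benzyloxy)-3-methoxyphenyl]-2-{4-[(2R,3S)-4-(4-(benzyloxy)-3-methoxyphenyl)-2,3-dimethylbutyl]-2,6-dimethoxyphenoxy}propan-1-ol
Conditions: 5, 5,7-di-tert-butyl-3-phenylbenzoxazolium BF4 (1.4 equiv), pyridine (1.4 equiv), MTBE, rt, 15 min; then 11, Ir(ppy)2(dtbbpy)PF6 (1.5 mol %), NiBr2·dtbbpy (7.5 mol %), quinuclidine (1.75 equiv), phthalimide (0.25 equiv), DMA/MTBE, 450 nm LEDs, rt
Reagents that add atoms: none beyond the numbered reactants (OH of 5 and Br of 11 are lost)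
Why: Metallaphotoredox NHC-mediated deoxygenative arylation, in which oxidation, deprotonation and β-scission of the pre-formed alcohol–benzoxazolium adduct release the primary C7' radical (not stereogenic, so C8' and C8 are safe), which Ni couples with the aryl bromide; the azolium salt is sub-stoichiometric to 5, so the C7''–OH stays free, and the mild Ir(ppy)2 excited state does not oxidise the arenes.

**Step 8**
Reactants: 12, the di-O-benzyl ether
Product: 13, (+)-(7''S,8S,8'R,8''R)-4,4''-dihydroxy-3,3',3'',5'-tetramethoxy-4',8''-oxy-8,8'-sesquineolignan-7''-ol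
Conditions: H2 (1 atm), 10% Pd/C, EtOAc/EtOH, rt, about 2 h (neutral; stop at full debenzylation)
Reagents that add atoms: none
Why: Catalytic hydrogenolysis, in which phenolic benzyl ethers cleave far faster than the secondary benzylic carbinol under neutral, acid-free conditions, and no stereocentre is touched.

## Compound list
1 | (S)-β-butyrolactone | C[C@H]1CC(=O)O1 | starting material
2 | (3S,4S)-3,4-dimethyloxetan-2-one | C[C@H]1[C@H](C)C(=O)O1 | intermediate
3 | 2-[4-(benzyloxy)-3-methoxyphenyl]acetic acid | COc1cc(CC(=O)O)ccc1OCc1ccccc1 | starting material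
4 | (2S,3S)-4-[4-(benzyloxy)-3-methoxyphenyl]-2,3-dimethylbutanoic acid | COc1cc(C[C@H](C)[C@H](C)C(=O)O)ccc1OCc1ccccc1 | intermediate
5 | (2S,3S)-4-[4-(benzyloxy)-3-methoxyphenyl]-2,3-dimethylbutan-1-ol | COc1cc(C[C@H](C)[C@H](C)CO)ccc1OCc1ccccc1 | intermediate
6 | 4-bromo-2,6-dimethoxyphenol | COc1cc(Br)cc(OC)c1O | starting material
7 | ethyl (S)-lactate | C[C@H](O)C(=O)OCC | starting material
8 | ethyl (2R)-2-(4-bromo-2,6-dimethoxyphenoxy)propanoate | COc1cc(Br)cc(OC)c1O[C@H](C)C(=O)OCC | intermediate
9 | (2R)-2-(4-bromo-2,6-dimethoxyphenoxy)propanal | COc1cc(Br)cc(OC)c1O[C@H](C)C=O | intermediate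
10 | 1-(benzyloxy)-4-bromo-2-methoxybenzene | COc1cc(Br)ccc1OCc1ccccc1 | starting material
11 | (1S,2R)-1-[4-(benzyloxy)-3-methoxyphenyl]-2-(4-bromo-2,6-dimethoxyphenoxy)propan-1-ol | COc1cc(Br)cc(OC)c1O[C@H](C)[C@@H](O)c1ccc(OCc2ccccc2)c(OC)c1 | intermediate
12 | 4,4''-di-O-benzyl ether of the target | COc1cc(C[C@H](C)[C@H](C)Cc2cc(OC)c(O[C@H](C)[C@@H](O)c3ccc(OCc4ccccc4)c(OC)c3)c(OC)c2)ccc1OCc1ccccc1 | intermediate
13 | (+)-(7''S,8S,8'R,8''R)-4,4''-dihydroxy-3,3',3'',5'-tetramethoxy-4',8''-oxy-8,8'-sesquineolignan-7''-ol | COc1cc(C[C@H](C)[C@H](C)Cc2cc(OC)c(O[C@H](C)[C@@H](O)c3ccc(O)c(OC)c3)c(OC)c2)ccc1O | target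

## Summary
**Total steps:** 8.
**Longest linear sequence:** 5 (steps 1→2→3→7→8, or 4→5→6→7→8).

**Three steps most likely to fail**
1. **Step 2 (the proposed new reaction).**
   - Risks: Ni insertion into the acyl C–O bond instead of the alkyl C–O bond. Carboxylate-initiated opening or oligomerisation of 2. Ni–C homolysis that epimerises the cis-dimethyl nickelalactone and erodes C8. Bibenzyl formation.
   - Fallback (known chemistry): copper-mediated SN2 opening of 2 with 4-(benzyloxy)-3-methoxybenzylmagnesium chloride (from the benzyl chloride, Mg, 2-MeTHF), CuBr·SMe2, TMSCl, THF/Me2S, −40 °C. This gives the same acid 4 with inversion.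
2. **Step 1.**
   - Risks: self-acylation or decomposition of the lactone enolate, over-methylation, and loss of the volatile product.
   - Fallback: Fráter–Seebach dianion methylation of ethyl (S)-3-hydroxybutanoate (LDA 2.2 equiv, MeI) to the anti (2S,3S)-hydroxy ester. Then LiOH saponification and retentive lactonisation (PhSO2Cl, pyridine) to 2. This adds two steps.
3. **Step 7.**
   - Risks: slow oxidative addition of the electron-rich bromide, protodehalogenation, and interference from the free carbinol.
   - Fallback: Appel iodination of 5, zinc insertion (Zn, LiCl), and Pd/SPhos Negishi coupling with the ester-stage bromide 8. Steps 5 and 6 are then run on the coupled ester before hydrogenolysis.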